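The rate constants can wait: the earlier runs first show you how far a flask can go at all, and that depends on two amounts, the Z charged and the G charged.

| setting | autumn | dusk | winter | eta | alpha | beta | delta | zeta | epsilon |
|---|---|---|---|---|---|---|---|---|---|
| G | 1.5 M | 1.5 M | 0.88 M | 1.5 M | 1.5 M | 2.5 M | 1.5 M | 0.40 M | 1.5 M |
| Z | 0.36 M | 1 M | 1.5 M | 0.800 M | 1.50 M | 1.50 M | 0.400 M | 1.50 M | 0.400 M |
| temperature | 25 °C | 55 °C | 25 °C | 35 °C | 50 °C | 70 °C | 30 °C | 50 °C | 80 °C |
| remark | run made earlier | run made earlier | run made earlier |  |  |  |  |  |  |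
| time |  |  |  | 3.0 min | 3.0 min | 3.0 min | 3.0 min | 3.0 min | 3.0 min |

| run | time / min | J / % | G / % |
|---|---|---|---|
| autumn | 0.667 | 3 | 87 |
| autumn | 2.50 | 14 | 80 |
| autumn | 3.00 | 19 | 78 |
| autumn | 5.00 | 20 | 76 |
| autumn | 8.00 | 22 | 76 |
| autumn | 10.0 | 23 | 75 |
| dusk | 0.250 | 39 | 48 |
| dusk | 0.417 | 51 | 38 |
| dusk | 0.667 | 60 | 34 |
| dusk | 1.00 | 65 | 33 |
| dusk | 2.00 | 68 | 34 |
| dusk | 3.00 | 67 | 33 |
| winter | 2.50 | 57 | 16 |
| winter | 5.00 | 79 | 3 |
| winter | 6.00 | 87 | 0 |
| winter | 8.00 | 89 | 3 |
| winter | 10.0 | 94 | 3 |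

(scatter of a reading: 2 percentage points)

- ranking by amount of J, in percent of the G charged, from high to low, at 3.0 min (eta / alpha / beta / delta / zeta / epsilon)
- the amount of J, in percent of the G charged of the flask you put first, at 3.0 min
- the amount of J, in percent of the G charged of the flask you put last, at 3.0 min

Look at the end of the dusk run: G has lost 67.0%, J reads 67%, and Z charged over G charged comes to 66.7%, while the autumn run, at 25 °C instead of 55 °C, ends with J at 23% against a ratio of 24.0%. So you may read that one G takes one Z, and that Z, where it is charged short of G, is the limiting reagent. Beta, with 2.5 M of G and 1.50 M of Z, has 60.0% as its ceiling, the Z charged over the G charged, and once that ratio passes one the ceiling is full yield, towards which the winter run climbs, its ratio being 1.70 and its J reading 94% at 10.0 min. My own ranking follows: alpha and zeta at 100%, then beta, then eta at 53.3%, then delta and epsilon at 26.7%.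

Time has to break the two ties. The autumn run at 3.00 min still reads 19%, short of its ceiling, whereas the dusk run, warmer and also richer in Z, reads 67% at 3.00 min, level with its ratio within the scatter, so I put delta at 30 °C behind epsilon at 80 °C, the two flasks differing in temperature and in nothing else. I put zeta ahead of alpha, since its Z stands at 3.75 times its G, more than the equal charges of alpha.

The forecast gives zeta > alpha > beta > eta > epsilon > delta, with 95% first and 22% last, holding that “J is capped by the limiting reagent”; its order is mine, and its two numbers are its own.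

The flask gives zeta > alpha > beta > eta > epsilon > delta, with >99.9% for zeta and 21.9% for delta, while beta reads 60.0% on its ceiling of 60.0% and eta reads 47.4% under its 53.3%.

    Q ⇌ X (K = 0.110, k = 0.0500 s⁻¹, Ea = 94.0 kJ mol⁻¹, ΔH = −75.0 kJ mol⁻¹)
    G + Z → D (k = 0.130 M⁻¹ s⁻¹, Ea = 62.0 kJ mol⁻¹)
    D ⇌ Q (K = 0.480, k = 0.0310 s⁻¹, Ea = 94.0 kJ mol⁻¹, ΔH = −2.00 kJ mol⁻¹)
    D → J (k = 0.110 s⁻¹, Ea = 72.0 kJ mol⁻¹)
    Z ⇌ L (K = 0.470, k = 0.170 s⁻¹, Ea = 72.0 kJ mol⁻¹, ΔH = 11.0 kJ mol⁻¹)
    (constants at 50 °C)

Now take zeta and cut its Z to 0.38 M, which is less than its 0.40 M of G, so that the ceiling drops to 95.0%. At 3.0 min that neighbouring flask holds 82.6% of J, under the ceiling, with 16% of its G and 8.0% of its Z still free.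

(All runs stem from a simulated flask with constants of no real substance; noise was put on by code.)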